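**Strategy**

Both one-carbon substituents on the benzene ring of the chroman, CH2O at C7 and CHO at C8, are disconnected together. An 8-fluorochroman is lithiated at C7 and loses LiF to the C7–C8 aryne; the ring oxygen O1 on C8a then steers (methoxymethoxy)methyllithium to C7 and the new carbanion to C8, where DMF formylates it, so two C–C bonds form in one flask. The precursor, (2R)-8-fluoro-5-methoxy-2-methyl-2-(4-methylpent-3-enyl)chroman, is made in three steps from 3,4-difluoroanisole and (R)-linalool, which supplies the C2 stereocentre: one fluorine is displaced in the pyran ring closure, the other is kept for the aryne. MOM removal, palmitoylation and a final allylic oxidation complete the target.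

Key step: step 4

Remark: commercial (R)-(−)-linalool sets the enantiomeric purity of all later compounds. C2 is (R) up to compound 19 and is named (S) in target 20 only because the new ketone changes the CIP ranking; the spatial arrangement is unchanged.

**Route**

Step 1
Reactants: 1 3,4-difluoroanisole
Product: 3 1,2-difluoro-3-iodo-4-methoxybenzene, via 2,3-difluoro-6-methoxyphenyllithium 2 (not isolated)
Conditions: LiN(i-Pr)2 (LDA), THF, −78 °C; I2, −78 °C → rt
Reagents that add atoms: iodine, II
Why: The ring proton flanked by methoxy and fluorine is the most acidic, so directed ortho-lithiation at −78 °C (below the temperature of LiF loss) followed by iodinolysis should give the iodide at that position only.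

Step 2
Reactants: 4 (R)-(−)-linalool [(3R)-3,7-dimethylocta-1,6-dien-3-ol]; 3 1,2-difluoro-3-iodo-4-methoxybenzene
Product: 6 (3R)-1-(2,3-difluoro-6-methoxyphenyl)-3,7-dimethyloct-6-en-3-ol, via B-alkyl-9-BBN adduct 5 (not isolated)
Conditions: 9-BBN (1.5 equiv), THF, 0 °C → rt; then 3, PdCl2(dppf) (5 mol %), 3 M NaOH aq, THF, 60 °C
Reagents that add atoms: none
Why: 9-BBN should hydroborate only the monosubstituted vinyl group (anti-Markovnikov, trisubstituted alkene untouched), and the B-alkyl Suzuki–Miyaura coupling joins the primary borane to the aryl iodide without touching the carbinol stereocentre carried over from linalool.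

Step 3
Reactants: 6 (3R)-1-(2,3-difluoro-6-methoxyphenyl)-3,7-dimethyloct-6-en-3-ol
Product: 8 (2R)-8-fluoro-5-methoxy-2-methyl-2-(4-methylpent-3-en-1-yl)chroman, via potassium alkoxide 7 (not isolated)
Conditions: KN(SiMe3)2 (KHMDS, 1.2 equiv), THF–DMPU, 0 °C → 65 °C
Reagents that add atoms: none
Why: Intramolecular SNAr in which the tertiary alkoxide displaces the fluorine ortho to the side chain (6-exo closure, activated by the neighbouring C–F bond and the meta methoxy group; the other fluorine is out of reach and methoxide is a far poorer leaving group), and since the C–O bond at the stereocentre is never broken the (R) configuration is retained.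

Step 4
Reactants: 8 (2R)-8-fluoro-5-methoxy-2-methyl-2-(4-methylpent-3-en-1-yl)chroman; 9 tributyl[(methoxymethoxy)methyl]stannane
Product: 15 (2R)-5-methoxy-7-[(methoxymethoxy)methyl]-2-methyl-2-(4-methylpent-3-en-1-yl)chroman-8-carbaldehyde, via (methoxymethoxy)methyllithium 10 (not isolated), via 7-lithio-8-fluorochroman 11 (not isolated), via chroman 7,8-aryne 12 (not isolated), via 8-lithiochroman adduct 13 (not isolated), via lithium hemiaminal alkoxide 14 (not isolated)
Conditions: flask A: 9 (3 equiv), n-BuLi, THF, −78 °C; flask B: 8, s-BuLi (1.05 equiv), PMDTA, THF, −78 °C; B into A, −78 → −40 °C; DMF, −78 → 0 °C; H2O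
Reagents that add atoms: N,N-dimethylformamide, CN(C)C=O
Why: Proposed new method: s-BuLi–PMDTA should remove the most acidic ring proton, C7–H beside fluorine (acidity control, whereas an uncomplexed alkyllithium could be drawn to C6 by the methoxy group), and on warming to about −40 °C aryllithium 11 loses LiF to give aryne 12, to which the primary α-alkoxyalkyllithium 10, present in excess, adds at C7 to leave aryllithium 13, which DMF formylates at C8 through adduct 14. The closest known reaction type is the three-component aryne coupling in which an aryne made from an ortho-lithiated fluoroarene takes up an alkyl- or aryllithium and the new aryllithium is trapped by an electrophile; the new element is an α-alkoxymethyllithium as the adding nucleophile, which should behave as a primary alkyllithium and should survive the temperature at which LiF is lost. No ring closes and no stereocentre is formed; C2 is remote and untouched. Regioselectivity of addition across C7–C8 is needed and is secured by O1 on C8a, whose inductive pull makes C7 the electrophilic terminus and stabilises the carbanion at C8, where it is also chelated by O1 and the MOM oxygens; the position of the aryne is fixed by the fluorine, because a C6-lithio species has no leaving group beside it. Chemoselectivity among the organolithiums is secured by the threefold excess and small size of 10 relative to aryllithiums 11 and 13, and the side-chain alkene and the ethers are inert to all of them.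

Step 5
Reactants: 15 (2R)-5-methoxy-7-[(methoxymethoxy)methyl]-2-methyl-2-(4-methylpent-3-en-1-yl)chroman-8-carbaldehyde
Product: 17 (2R)-7-(hydroxymethyl)-5-methoxy-2-methyl-2-(4-methylpent-3-en-1-yl)chroman-8-carbaldehyde, via alkoxymethyl-bipyridinium triflate 16 (not isolated)
Conditions: TMSOTf, 2,2'-bipyridyl, CH2Cl2, 0 °C → rt; then H2O
Reagents that add atoms: none
Why: Silylation of the acetal methoxy oxygen and capture of the resulting oxocarbenium ion by bipyridyl give salt 16, which water hydrolyses to the alcohol; this aprotic MOM cleavage avoids protic acid strong enough to hydrolyse a formaldehyde acetal, which would also threaten the trisubstituted alkene, and it should leave the aldehyde and the tertiary aryl ether alone.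

Step 6
Reactants: 17 (2R)-7-(hydroxymethyl)-5-methoxy-2-methyl-2-(4-methylpent-3-en-1-yl)chroman-8-carbaldehyde; 18 palmitoyl chloride
Product: 19 [(2R)-8-formyl-5-methoxy-2-methyl-2-(4-methylpent-3-en-1-yl)chroman-7-yl]methyl hexadecanoate
Conditions: pyridine, CH2Cl2, 0 °C → rt
Reagents that add atoms: none
Why: Nucleophilic acyl substitution at the acid chloride by the primary benzylic alcohol, whose open hydroxy-aldehyde form should be favoured over the lactol because the aldehyde is deactivated by the ortho and para oxygen donors; the ester is made before the ketone so that no base meets the β-aryloxy ketone of the target.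

Step 7
Reactants: 19 [(2R)-8-formyl-5-methoxy-2-methyl-2-(4-methylpent-3-en-1-yl)chroman-7-yl]methyl hexadecanoate
Product: 20 [(2S)-8-formyl-5-methoxy-2-methyl-2-(4-methyl-2-oxopent-3-en-1-yl)chroman-7-yl]methyl hexadecanoate (target)
Conditions: CrO3, 3,5-dimethylpyrazole, CH2Cl2, −20 °C
Reagents that add atoms: chromium trioxide, O=[Cr](=O)=O
Why: Allylic oxidation by the CrO3–3,5-dimethylpyrazole complex should convert the C2' methylene beside the trisubstituted alkene into the conjugated ketone (methylene preferred over the allylic methyl groups, benzylic C4 and C7 methylenes deactivated by the ring aldehyde and the ester oxygen) under cold, non-basic conditions that avoid retro-oxa-Michael opening of the β-aryloxy ketone, so C2 keeps its configuration.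

**Compound list**

1 | 3,4-difluoroanisole | COc1ccc(F)c(F)c1 | starting material
2 | (2,3-difluoro-6-methoxyphenyl)lithium | COc1ccc(F)c(F)c1[Li] | intermediate
3 | 1,2-difluoro-3-iodo-4-methoxybenzene | COc1ccc(F)c(F)c1I | intermediate
4 | (R)-(−)-linalool, (3R)-3,7-dimethylocta-1,6-dien-3-ol | CC(C)=CCC[C@](C)(C=C)O | starting material
5 | (3S)-1-(9-borabicyclo[3.3.1]nonan-9-yl)-3,7-dimethyloct-6-en-3-ol (same spatial arrangement as 4) | CC(C)=CCC[C@](C)(CCB1C2CCCC1CCC2)O | intermediate
6 | (3R)-1-(2,3-difluoro-6-methoxyphenyl)-3,7-dimethyloct-6-en-3-ol | COc1ccc(F)c(F)c1CC[C@](C)(O)CCC=C(C)C | intermediate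
7 | potassium (3R)-1-(2,3-difluoro-6-methoxyphenyl)-3,7-dimethyloct-6-en-3-olate | COc1ccc(F)c(F)c1CC[C@](C)([O-])CCC=C(C)C.[K+] | intermediate
8 | (2R)-8-fluoro-5-methoxy-2-methyl-2-(4-methylpent-3-en-1-yl)chroman | COc1ccc(F)c2O[C@](C)(CCC=C(C)C)CCc12 | intermediate
9 | tributyl[(methoxymethoxy)methyl]stannane | CCCC[Sn](CCCC)(CCCC)COCOC | starting material
10 | (methoxymethoxy)methyllithium | [Li]COCOC | intermediate
11 | [(2R)-8-fluoro-5-methoxy-2-methyl-2-(4-methylpent-3-en-1-yl)chroman-7-yl]lithium | COc1cc([Li])c(F)c2O[C@](C)(CCC=C(C)C)CCc12 | intermediate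
12 | (2R)-5-methoxy-2-methyl-2-(4-methylpent-3-en-1-yl)-7,8-didehydrochroman (C7–C8 aryne) | COC1=CC#CC2=C1CC[C@@](C)(CCC=C(C)C)O2 | intermediate
13 | [(2R)-5-methoxy-7-[(methoxymethoxy)methyl]-2-methyl-2-(4-methylpent-3-en-1-yl)chroman-8-yl]lithium | COCOCc1cc(OC)c2c(c1[Li])O[C@](C)(CCC=C(C)C)CC2 | intermediate
14 | lithium (dimethylamino)[(2R)-5-methoxy-7-[(methoxymethoxy)methyl]-2-methyl-2-(4-methylpent-3-en-1-yl)chroman-8-yl]methanolate | COCOCc1cc(OC)c2c(c1C([O-])N(C)C)O[C@](C)(CCC=C(C)C)CC2.[Li+] | intermediate
15 | (2R)-5-methoxy-7-[(methoxymethoxy)methyl]-2-methyl-2-(4-methylpent-3-en-1-yl)chroman-8-carbaldehyde | COCOCc1cc(OC)c2c(c1C=O)O[C@](C)(CCC=C(C)C)CC2 | intermediate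
16 | 1-[({(2R)-8-formyl-5-methoxy-2-methyl-2-(4-methylpent-3-en-1-yl)chroman-7-yl}methoxy)methyl]-2-(pyridin-2-yl)pyridinium triflate | COc1cc(COC[n+]3ccccc3-c3ccccn3)c(C=O)c2O[C@](C)(CCC=C(C)C)CCc12.[O-]S(=O)(=O)C(F)(F)F | intermediate
17 | (2R)-7-(hydroxymethyl)-5-methoxy-2-methyl-2-(4-methylpent-3-en-1-yl)chroman-8-carbaldehyde | OCc1cc(OC)c2c(c1C=O)O[C@](C)(CCC=C(C)C)CC2 | intermediate
18 | palmitoyl chloride (hexadecanoyl chloride) | CCCCCCCCCCCCCCCC(=O)Cl | starting material
19 | [(2R)-8-formyl-5-methoxy-2-methyl-2-(4-methylpent-3-en-1-yl)chroman-7-yl]methyl hexadecanoate | CCCCCCCCCCCCCCCC(=O)OCc1cc(OC)c2c(c1C=O)O[C@](C)(CCC=C(C)C)CC2 | intermediate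
20 | [(2S)-8-formyl-5-methoxy-2-methyl-2-(4-methyl-2-oxopent-3-en-1-yl)chroman-7-yl]methyl hexadecanoate | CCCCCCCCCCCCCCCC(=O)OCc1cc(OC)c2c(c1C=O)O[C@](C)(CC(=O)C=C(C)C)CC2 | target

**Step count**

Total steps: 7. Longest linear sequence: 7 steps (from 3,4-difluoroanisole 1 to target 20; 6 from linalool 4).

**Steps most likely to fail**

1. Step 4 (new method).
What may go wrong:
- the α-alkoxyalkyllithium decomposes before LiF loss sets in;
- aryllithiums 11 and 13 compete with 10 for the aryne;
- partial lithiation at C6 beside the methoxy group;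
- intramolecular ene capture of the aryne by the side-chain alkene.

Fallback, known chemistry only and without an aryne. It sets out from linalool 4 through its borane 5 and comes back to the route at 17. Commercial 4-bromo-3-fluoroanisole is lithiated between fluorine and methoxy (LiN(i-Pr)2, THF, −78 °C) and iodinated to 1-bromo-2-fluoro-3-iodo-4-methoxybenzene F1. B-alkyl Suzuki–Miyaura coupling of 5 at the C–I bond (PdCl2(dppf), NaOH aq, THF) should give (3R)-1-(3-bromo-2-fluoro-6-methoxyphenyl)-3,7-dimethyloct-6-en-3-ol F2. SNAr closure as in step 3 (KN(SiMe3)2, THF–DMPU) gives (2R)-8-bromo-5-methoxy-2-methyl-2-(4-methylpent-3-en-1-yl)chroman F3. Bromine–lithium exchange (n-BuLi, THF, −78 °C) and DMF give (2R)-5-methoxy-2-methyl-2-(4-methylpent-3-en-1-yl)chroman-8-carbaldehyde F4. Addition of lithium N,N,N'-trimethylethylenediamide, LiN(Me)CH2CH2NMe2, masks the aldehyde as the lithium α-amino alkoxide F5, a strong ortho-director whose only free neighbouring position is C7. Lithiation there (n-BuLi, THF, −20 °C), quench with gaseous formaldehyde and aqueous work-up should deliver 17 directly.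

2. Step 7.
What may go wrong:
- oxidation at the electron-rich benzylic C4 methylene or at the allylic methyl groups alongside C2';
- incomplete conversion with the large excess of oxidant.

Fallback, a stepwise oxygen transposition in place of C–H oxidation. It sets out from 19 and comes back at 20. Hydroxyselenation of the trisubstituted alkene (N-(phenylseleno)phthalimide, H2O, cat. camphorsulfonic acid, CH2Cl2) should give the Markovnikov β-hydroxy selenide [(2S)-8-formyl-2-[4-hydroxy-4-methyl-3-(phenylselanyl)pentyl]-5-methoxy-2-methylchroman-7-yl]methyl hexadecanoate F6 (both C3' epimers). Oxidation with NaIO4 (NaHCO3, aq THF) and spontaneous syn-elimination, possible only towards C2', give the tertiary allylic alcohol [(2S)-8-formyl-2-[(2E)-4-hydroxy-4-methylpent-2-en-1-yl]-5-methoxy-2-methylchroman-7-yl]methyl hexadecanoate F7. Babler–Dauben oxidative transposition with pyridinium chlorochromate, [C5H5NH][CrO3Cl], in CH2Cl2 then moves the oxygen to C2' and gives enone 20.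

3. Step 3.
What may go wrong:
- slow fluoride displacement on the methoxy-bearing ring, so that decomposition at the temperature needed competes with ring closure.

Fallback, metal activation of the arene. It sets out from 6 and comes back at 8. Heating 6 with Cr(CO)6 (Bu2O–THF, reflux) should give the η6-arene complex tricarbonyl[(3R)-1-(2,3-difluoro-6-methoxyphenyl)-3,7-dimethyloct-6-en-3-ol]chromium F8 (zerovalent chromium). KOt-Bu in THF at room temperature should then close the ring by SNAr on the strongly activated complexed fluoroarene to give tricarbonyl[(2R)-8-fluoro-5-methoxy-2-methyl-2-(4-methylpent-3-en-1-yl)chroman]chromium F9 (planar diastereomers, irrelevant after demetalation). Air and light in MeCN remove the metal and return 8.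

**Further compounds**

F1 | step 4 | 1-bromo-2-fluoro-3-iodo-4-methoxybenzene | COc1ccc(Br)c(F)c1I
F2 | step 4 | (3R)-1-(3-bromo-2-fluoro-6-methoxyphenyl)-3,7-dimethyloct-6-en-3-ol | COc1ccc(Br)c(F)c1CC[C@](C)(O)CCC=C(C)C
F3 | step 4 | (2R)-8-bromo-5-methoxy-2-methyl-2-(4-methylpent-3-en-1-yl)chroman | COc1ccc(Br)c2O[C@](C)(CCC=C(C)C)CCc12
F4 | step 4 | (2R)-5-methoxy-2-methyl-2-(4-methylpent-3-en-1-yl)chroman-8-carbaldehyde | COc1ccc(C=O)c2O[C@](C)(CCC=C(C)C)CCc12
F5 | step 4 | lithium α-amino alkoxide of F4 with N,N,N'-trimethylethylenediamine | COc1ccc(C([O-])N(C)CCN(C)C)c2O[C@](C)(CCC=C(C)C)CCc12.[Li+]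
F6 | step 7 | [(2S)-8-formyl-2-[4-hydroxy-4-methyl-3-(phenylselanyl)pentyl]-5-methoxy-2-methylchroman-7-yl]methyl hexadecanoate | CCCCCCCCCCCCCCCC(=O)OCc1cc(OC)c2c(c1C=O)O[C@](C)(CCC([Se]c1ccccc1)C(C)(C)O)CC2
F7 | step 7 | [(2S)-8-formyl-2-[(2E)-4-hydroxy-4-methylpent-2-en-1-yl]-5-methoxy-2-methylchroman-7-yl]methyl hexadecanoate | CCCCCCCCCCCCCCCC(=O)OCc1cc(OC)c2c(c1C=O)O[C@](C)(C/C=C/C(C)(C)O)CC2
F8 | step 3 | tricarbonyl[η6-(3R)-1-(2,3-difluoro-6-methoxyphenyl)-3,7-dimethyloct-6-en-3-ol]chromium | COc1ccc(F)c(F)c1CC[C@](C)(O)CCC=C(C)C.[Cr].[C-]#[O+].[C-]#[O+].[C-]#[O+]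
F9 | step 3 | tricarbonyl[η6-(2R)-8-fluoro-5-methoxy-2-methyl-2-(4-methylpent-3-en-1-yl)chroman]chromium | COc1ccc(F)c2O[C@](C)(CCC=C(C)C)CCc12.[Cr].[C-]#[O+].[C-]#[O+].[C-]#[O+]
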